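A plateau tempts you to call a reaction finished, but flat readings tell you that the target stopped rising, not why, and the remedy depends on why. Oak is the flask asked about, followed so far; cedar is an earlier run.

| setting | oak | cedar | flask |
|---|---|---|---|
| starting material | 0.050 M | 0.075 M | 0.050 M |
| second substrate | 0.045 M | 0.045 M | 0.0450 M |
| free enzyme | 5 µM | 5 µM | 5.0 µM |
| temperature | 40 °C | 35 °C | 40 °C |
| remark | the very flask that is asked about, followed so far | run made earlier |  |
| time |  |  | 80 min |

| run | time / min | target / % |
|---|---|---|
| oak | 6.00 | 4.0 |
| oak | 15.0 | 8.8 |
| oak | 30.0 | 10.6 |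
| oak | 50.0 | 9.5 |
| oak | 60.0 | 10.5 |
| cedar | 1.33 | 2.4 |
| cedar | 4.00 | 2.2 |
| cedar | 8.00 | 5.3 |
| cedar | 12.0 | 3.2 |
| cedar | 15.0 | 6.2 |

(each reading ± 1 percentage point)

- spring: at 80 min raise the temperature by 15 K, then wait 40 min
- dusk: at 80 min add free enzyme, 100% of the amount charged, then wait 40 min
- noon: at 80 min add second substrate, 50.0% of the amount charged, then wait 40 min
- dawn: at 80 min take out 90% of the first product then present, then wait 40 min
- summer: change nothing and wait 40 min more

- additions leave the volume as it is
- what was read earlier has a scatter of 1 percentage point, one standard deviation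

- target, in percent of the starting material first charged, at 80 min
- which option adds most target ("none" when 2 percentage points or less is all one gets) (spring / dusk / noon / dawn / summer / none)
- target present, in percent of the starting material first charged, after dawn
- target present, in percent of the starting material first charged, after summer

Cedar's readings end at 15.0 min and show no plateau, so reckon from oak, whose last three readings average 10.2%, a reading with its scatter. Multiply by the starting material charged and divide by the enzyme charged, and you get 1020 molecules of target standing per molecule of enzyme charged: the net turnover of the charge.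

Now solve both ends. At one end the stall is an equilibrium. A catalyst moves no equilibrium, so fresh enzyme adds nothing, and taking out first product pays. At the other end the working life of the catalyst ends the rise. The net turnover is then a constant of the enzyme at these charges of substrate and this temperature, and a second full charge adds 10 percentage points. The real gain from dusk should lie between nothing and that figure.

These readings do not separate the two ends, so what follows is my judgement, not proof. Read as an equilibrium, oak's plateau lies far towards the starting side, and I find a tiring enzyme the likelier story. I therefore take the catalyst end: target near the plateau at the asked time, and dusk as the best option.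

The forecast differs on the option: it gives 10.3%, names dawn as best with 15% after it and 10.4% after summer, judging “a reversible enzymatic transfer more likely”.

The flask gives 8.91% at 80 min; dusk is best and adds 8.7 points, while dawn ends at 6.86% and summer at 6.64%.

    starting material + free enzyme ⇌ first complex (K = 9.60 L mol⁻¹, k = 7110 L mol⁻¹ s⁻¹, Ea = 31.0 kJ mol⁻¹, ΔH = −40.0 kJ mol⁻¹)
    first complex ⇌ loaded enzyme + first product (K = 0.130 M, k = 6.23 s⁻¹, Ea = 73.0 kJ mol⁻¹, ΔH = −53.0 kJ mol⁻¹)
    second complex → free enzyme + target (k = 7.31 s⁻¹, Ea = 70.0 kJ mol⁻¹)
    second substrate + loaded enzyme ⇌ second complex (K = 74.0 L mol⁻¹, k = 979 L mol⁻¹ s⁻¹, Ea = 39.0 kJ mol⁻¹, ΔH = 10.0 kJ mol⁻¹)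
    second substrate + target → over-reaction product (k = 0.0181 L mol⁻¹ s⁻¹, Ea = 76.0 kJ mol⁻¹)
    free enzyme → unfolded enzyme (k = 5.86 × 10⁻⁶ s⁻¹, Ea = 259 kJ mol⁻¹)
    free enzyme → spent catalyst (k = 6.13 × 10⁻⁴ s⁻¹, Ea = 96.0 kJ mol⁻¹)
    (constants at 40 °C)

That gain lies between nothing and my 10 points, as the net turnover set it; at 80.0 min this flask holds spent catalyst at 78.0% of the catalyst charged and free enzyme at 11.4%. For the neighbour charged with 2.0 × 10⁻⁵ M of free enzyme, the same number gives 40.8%, and that flask holds 42.9%. The gain rests in part on first complex falling back to starting material and free enzyme, the form that dies: in the run without that step, dusk adds 0.34 points instead of 8.7 points.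

The readings were generated by integration from invented constants, noise included.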